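(The runs are calculated with constants of no real substance.)

| setting | midnight | dawn | flask |
|---|---|---|---|
| left-handed substrate | 0.20 M | 0.20 M | 0.20 M |
| right-handed substrate | 0.20 M | 0.20 M | 0.20 M |
| partner | 0.060 M (fed, over 15 h) | 0.090 M (fed, over 15 h) | 0.120 M (fed, over 15 h) |
| free catalyst | 0.74 mM | 0.74 mM | 0.74 mM |
| remark | run made earlier; the fed solution adds 0.20 times the starting volume | run made earlier; the fed solution adds 0.20 times the starting volume | the fed solution adds 0.20 times the starting volume |
| time |  |  | 30 h |

| run | time / h | right-handed substrate / % | left-handed substrate / % |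
|---|---|---|---|
| midnight | 1.50 | 50.5 | 49.7 |
| midnight | 5.00 | 49.6 | 48.3 |
| midnight | 8.00 | 50.1 | 47.8 |
| midnight | 12.0 | 50.1 | 45.8 |
| midnight | 20.0 | 50.2 | 42.2 |
| midnight | 25.0 | 49.9 | 41.0 |
| dawn | 4.00 | 49.9 | 48.3 |
| dawn | 8.00 | 50.3 | 46.8 |
| dawn | 12.0 | 50.5 | 42.7 |
| dawn | 15.0 | 49.6 | 41.2 |
| dawn | 20.0 | 49.6 | 38.5 |
| dawn | 25.0 | 50.1 | 36.5 |

(scatter of a reading: 0.5 percentage points)

* whether the excess of right-handed substrate over left-handed substrate among what is left of the two reaches 90 % by 30 h (yes / no)
* the highest excess of right-handed substrate over left-handed substrate among what is left of the two up to 30 h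

- free catalyst is single-handed; left-handed substrate and right-handed substrate are mirror images of each other, charged as a racemate, each of them at the stated concentration
- charges are per starting volume, the dose included; the dosed solution carries all of it
- the analysis behind the earlier runs scatters by 0.5 percentage points, standard deviation

A small charge of partner, 0.060 M in the midnight run, had cost 0.0360 M of left-handed substrate at 25.0 h, while right-handed substrate still read 49.9 %. I called the left-handed substrate lost per partner charged, up to a stated time, the partner yield φ. At 25.0 h the midnight run read φ = 0.600 and the dawn run, on 0.090 M, read 0.600, so I scaled the loss with the charge. Partner is the limiting reagent in the flask, at 0.120 M against 0.20 M of left-handed substrate. With right-handed substrate intact, the excess is the loss φ·cB divided by the two substrate charges together less φ·cB, where cB is the partner charge.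

The flask is asked at 30 h, so φ had to be carried past the last reading. The dawn run gained 0.0889 in φ over its last interval, and the stretch still missing is equally long. Stopping at 25.0 h gives the flask 22.0 %, and an unfallen gain gives 26.1 %. Replacing the curve by the mean of these two, I took φ = 0.644, left-handed substrate lost per partner charged by 30 h, which gives the flask 23.9 %.

My second way let the gain shrink by the ratio of the last two dawn gains. That gave φ = 0.666 and 25.0 %. This way is the weaker one: its ratio rests on differences of 2.7 percentage points and 2 points between readings that scatter by 0.5 points. I kept the mean. For 90 % the flask needs φ = 1.58, above the one substrate per partner I assumed.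

The forecast said no and 24 %, on the ground that “Left-handed loss scales with the partner fed”.

The flask gave no and 23.5 %.

    free catalyst + left-handed substrate ⇌ catalyst intermediate A (K = 8.70 L mol⁻¹, k = 25000 L mol⁻¹ h⁻¹)
    free catalyst + right-handed substrate ⇌ catalyst intermediate B (K = 2.20 L mol⁻¹, k = 550 L mol⁻¹ h⁻¹)
    partner + catalyst intermediate A → free catalyst + left-handed product (k = 300 L mol⁻¹ h⁻¹)
    partner + catalyst intermediate B → free catalyst + right-handed product (k = 5.50 L mol⁻¹ h⁻¹)
    partner → decomposed reagent (k = 0.0400 h⁻¹)
    partner → decomposition product (k = 3.80 × 10⁻⁵ h⁻¹)

In the flask, partner's half-life by its step with catalyst intermediate A was 7.8 h at 12.6 h, shorter than the 17 h of its turning into decomposed reagent at 30.0 h, a first-order step with the same half-life at either time. The flask's φ came to 0.638 at 30.0 h, with 7.5 % of the partner left. For the neighbouring flask with 0.048 M of partner, my φ gives a loss of 0.0309 M and an excess of 8.37 %; the simulation gave 8.65 %.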